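**Plan**

- Ring A is a phloroglucinol whose three oxygens must differ: O1 on C8a (free, flanked by the C8 prenyl group), O7 and O5. A cyclobutenone/ynol ether benzannulation delivers exactly this pattern, cutting C8–C8a, C6–C7 and C4a–C8a.
- Ring C is cut at O1–C2 (6-endo oxa-Michael), C3–C4 (acetylide addition to an aldehyde) and C4–C4a (ortho-formylation); ring B is cut at its C5'–prenyl bond.
- Forward: ring A is made from cyclobutenone 8 and silyl ynol ether 14; C4a is formylated; the ring B acetylide (from 5-bromovanillin) is added; oxidation gives the ynone; ring C closes; fluoride frees the three hydroxyls.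
- Stereochemistry: the target has no stereocentre and no stereogenic alkene. The one carbinol centre on the route (30) is racemic and is erased by oxidation in step 14.

Key step: step 6

Remark on the chemistry: ring A atoms carry flavone numbering (O1, C4a, C5 to C8, C8a) throughout. The alkyne partner is a triisopropylsilyl ynol ether because alkyl ynol ethers with β-hydrogens can lose alkene by retro-ene fragmentation near the benzannulation temperature, whereas a silyl ynol ether has no such pathway. Assumption: ketene is drawn from a standard acetone-pyrolysis generator; ethynylmagnesium bromide (THF solution) and tributyl(prenyl)stannane are bought.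

**Route**

Step 1
Reactants: 1 2-(trimethylsilyl)ethanol; 2 trichloroethylene
Product: 3 {2-[(E)-1,2-dichloroethenoxy]ethyl}trimethylsilane
Conditions: KH, THF, 0 °C; then 2, –50 °C to rt
Reagents that add atoms: none
Why: The potassium alkoxide dehydrochlorinates trichloroethylene to dichloroacetylene and adds to it anti to give the E dichlorovinyl ether (first stage of the Greene ynol ether synthesis); the β-silyl alkoxide is kept cold so that Peterson-type fragmentation does not compete.

Step 2
Reactants: 3 {2-[(E)-1,2-dichloroethenoxy]ethyl}trimethylsilane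
Product: 5 [2-(ethynyloxy)ethyl]trimethylsilane, via lithium [2-(trimethylsilyl)ethoxy]acetylide 4 (not isolated)
Conditions: n-BuLi (2.3 equiv), THF, –78 to –40 °C; MeOH, –78 °C
Reagents that add atoms: none
Why: β-Elimination of HCl followed by chlorine–lithium exchange (second stage of the Greene synthesis) gives the lithium alkoxyacetylide, which methanol protonates on carbon.

Step 3
Reactants: 5 [2-(ethynyloxy)ethyl]trimethylsilane; 6 acetone
Product: 8 3-[2-(trimethylsilyl)ethoxy]cyclobut-2-en-1-one, via ketene 7 (not isolated)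
Conditions: ketene gas (pyrolysis of 6, hot-filament generator, excess) passed into 5, CH2Cl2, 0 °C
Reagents that add atoms: none
Why: Ketene–alkoxyacetylene (2+2) cycloaddition, known for ethoxyacetylene: the electron-rich terminal alkyne carbon attacks the ketene carbonyl carbon, so the alkoxy group ends at C3 of the cyclobutenone.

Step 4
Reactants: 9 prenyl bromide (1-bromo-3-methylbut-2-ene); 10 ethynylmagnesium bromide
Product: 11 5-methylhex-4-en-1-yne
Conditions: 10 (2 equiv), CuCl (5 mol %), THF, 0 °C to rt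
Reagents that add atoms: none
Why: Allylic substitution of the primary allylic bromide by the alkynyl Grignard reagent under monovalent copper catalysis gives the skipped enyne at the unhindered terminus; excess Grignard reagent suppresses double allylation.

Step 5
Reactants: 11 5-methylhex-4-en-1-yne
Product: 14 triisopropyl[(5-methylhex-4-en-1-yn-1-yl)oxy]silane, via lithium 5-methylhex-4-en-1-yn-1-ide 12 (not isolated), via lithium 5-methylhex-4-en-1-yn-1-olate 13 (not isolated)
Conditions: n-BuLi, THF, –78 °C; t-BuOOLi [from t-BuOOH + LiN(SiMe3)2], –78 to 0 °C; i-Pr3SiOTf, –78 °C to rt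
Reagents that add atoms: tert-butyl hydroperoxide, CC(C)(C)OO; triisopropylsilyl triflate, CC(C)[Si](C(C)C)(C(C)C)OS(=O)(=O)C(F)(F)F
Why: Electrophilic oxygenation of the lithium acetylide by lithium tert-butyl peroxide (Julia ynolate synthesis) gives the lithium ynolate, which the bulky silyl triflate traps on oxygen as the silyl ynol ether.

Step 6
Reactants: 8 3-[2-(trimethylsilyl)ethoxy]cyclobut-2-en-1-one; 14 triisopropyl[(5-methylhex-4-en-1-yn-1-yl)oxy]silane
Product: 19 2-(3-methylbut-2-en-1-yl)-3-[(triisopropylsilyl)oxy]-5-[2-(trimethylsilyl)ethoxy]phenol, via vinylketene 15 (not isolated), via 4-vinylcyclobutenone 16 (not isolated), via dienylketene 17 (not isolated), via cyclohexa-2,4-dienone 18 (not isolated)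
Conditions: 14 (1.3 equiv), toluene (0.4 M), 80 °C then 110 °C, Ar
Reagents that add atoms: none
Why: Heating opens 8 by four-electron electrocyclic cleavage to the 3-alkoxyvinylketene 15, whose ketene carbonyl carbon is the future C8a; the silyl ynol ether adds across the ketene C=C in a (2+2) step (new bonds C8–C8a and C6–C7) to give 16. A second four-electron opening of 16 gives dienylketene 17, which closes ring A by a thermal six-electron disrotatory electrocyclisation (C4a–C8a) to dienone 18, and enolisation gives the phenol. This is the Danheiser benzannulation of a cyclobutenone with a heteroatom-substituted alkyne. No stereocentre remains in the product; the centre in 16 is transient and racemic. The selectivity needed is the orientation of the (2+2) step: the siloxy donor makes the prenyl-bearing alkyne carbon the nucleophile toward the ketene carbonyl carbon, so the free hydroxyl ends on C8a next to the C8 prenyl group, O7 carries silicon, O5 carries the silylethyl group and C4a is the only open ortho carbon. The silyl ynol ether is used in excess to outrun self-reaction of the vinylketene.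

Step 7
Reactants: 19 2-(3-methylbut-2-en-1-yl)-3-[(triisopropylsilyl)oxy]-5-[2-(trimethylsilyl)ethoxy]phenol
Product: 20 2-hydroxy-3-(3-methylbut-2-en-1-yl)-4-[(triisopropylsilyl)oxy]-6-[2-(trimethylsilyl)ethoxy]benzaldehyde
Conditions: MgCl2 (anhydrous), Et3N, (CH2O)n, MeCN, 80 °C; aq NH4Cl
Reagents that add atoms: paraformaldehyde (as formaldehyde), C=O
Why: Magnesium phenoxide-directed ortho-formylation (Casnati–Skattebøl): formaldehyde is delivered inside the magnesium chelate only ortho to the free hydroxyl, C8 is blocked, so the formyl group enters at C4a and not at C6, a second formaldehyde serving as hydride acceptor.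

Step 8
Reactants: 21 5-bromovanillin
Product: 22 3-bromo-4,5-dihydroxybenzaldehyde
Conditions: AlCl3, pyridine, CH2Cl2, reflux; aq HCl
Reagents that add atoms: none
Why: Lewis acid demethylation of an ortho-hydroxyanisole: AlCl3 is held by the phenoxide and the neighbouring methoxy oxygen and pyridine removes the activated methyl group (AlCl3–pyridine ether cleavage), a standard conversion of 5-halovanillins into catechols.

Step 9
Reactants: 22 3-bromo-4,5-dihydroxybenzaldehyde
Product: 23 3-bromo-5-hydroxy-4-methoxybenzaldehyde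
Conditions: MeI (1.1 equiv), Li2CO3, DMF, 40 °C
Reagents that add atoms: iodomethane, CI
Why: Regioselective Williamson methylation: the hydroxyl para to the formyl group is the more acidic, so the weak base Li2CO3 forms only that phenoxide.

Step 10
Reactants: 23 3-bromo-5-hydroxy-4-methoxybenzaldehyde
Product: 24 3-bromo-4-methoxy-5-[(triisopropylsilyl)oxy]benzaldehyde
Conditions: i-Pr3SiCl, imidazole, DMF, rt
Reagents that add atoms: triisopropylsilyl chloride, CC(C)[Si](Cl)(C(C)C)C(C)C
Why: Imidazole-promoted O-silylation of a phenol; the triisopropylsilyl ether tolerates the coupling, olefination and organolithium steps that follow and leaves with fluoride at the end.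

Step 11
Reactants: 24 3-bromo-4-methoxy-5-[(triisopropylsilyl)oxy]benzaldehyde; 25 tributyl(3-methylbut-2-en-1-yl)stannane
Product: 26 4-methoxy-3-(3-methylbut-2-en-1-yl)-5-[(triisopropylsilyl)oxy]benzaldehyde
Conditions: 25 (1.3 equiv), Pd(PPh3)4 (5 mol %), DMF, 100 °C
Reagents that add atoms: none
Why: Stille coupling: zerovalent palladium inserts into the aryl–bromine bond, the allylstannane transmetalates and reductive elimination at the primary allyl terminus gives the linear prenyl arene; aldehyde and silyl ether are tolerated under these fluoride-free conditions.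

Step 12
Reactants: 26 4-methoxy-3-(3-methylbut-2-en-1-yl)-5-[(triisopropylsilyl)oxy]benzaldehyde
Product: 27 [5-(2,2-dibromoethenyl)-2-methoxy-3-(3-methylbut-2-en-1-yl)phenoxy]triisopropylsilane
Conditions: CBr4, PPh3, Zn dust, CH2Cl2, 0 °C to rt
Reagents that add atoms: carbon tetrabromide, BrC(Br)(Br)Br
Why: First stage of the Corey–Fuchs reaction: Wittig olefination of the aldehyde by the ylide Ph3P=CBr2 under neutral conditions that leave the silyl ether and the prenyl alkene untouched.

Step 13
Reactants: 27 [5-(2,2-dibromoethenyl)-2-methoxy-3-(3-methylbut-2-en-1-yl)phenoxy]triisopropylsilane; 20 2-hydroxy-3-(3-methylbut-2-en-1-yl)-4-[(triisopropylsilyl)oxy]-6-[2-(trimethylsilyl)ethoxy]benzaldehyde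
Product: 30 racemic 2-{1-hydroxy-3-[4-methoxy-3-(3-methylbut-2-en-1-yl)-5-(triisopropylsilyloxy)phenyl]prop-2-yn-1-yl}-6-(3-methylbut-2-en-1-yl)-5-(triisopropylsilyloxy)-3-[2-(trimethylsilyl)ethoxy]phenol, via lithium arylacetylide 28 (not isolated), via lithium phenoxide 29 (not isolated)
Conditions: 27 (1.4 equiv), n-BuLi (2.8 equiv), THF, –78 to 0 °C; 20 + LiN(SiMe3)2 (1.0 equiv), THF, –78 °C, added at –78 °C, then to 0 °C; aq NH4Cl
Reagents that add atoms: none
Why: The second stage of the Corey–Fuchs reaction (bromine–lithium exchange, Fritsch–Buttenberg–Wiechell shift, deprotonation) gives the lithium acetylide, which adds 1,2 to the salicylaldehyde carried as its lithium phenoxide, as is known for free salicylaldehydes; the new carbinol centre forms without control as the racemate and is removed in step 14.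

Step 14
Reactants: 30 the racemic propargylic alcohol of step 13
Product: 31 1-{2-hydroxy-3-(3-methylbut-2-en-1-yl)-4-[(triisopropylsilyl)oxy]-6-[2-(trimethylsilyl)ethoxy]phenyl}-3-{4-methoxy-3-(3-methylbut-2-en-1-yl)-5-[(triisopropylsilyl)oxy]phenyl}prop-2-yn-1-one
Conditions: activated MnO2 (excess), CH2Cl2, rt
Reagents that add atoms: none
Why: Chemoselective MnO2 oxidation of a benzylic, propargylic alcohol to the ortho-hydroxyaryl ynone; the phenol, once hydrogen-bonded to the new carbonyl, and the prenyl alkenes are not touched.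

Step 15
Reactants: 31 the ortho-hydroxyaryl ynone of step 14
Product: 32 2-{4-methoxy-3-(3-methylbut-2-en-1-yl)-5-[(triisopropylsilyl)oxy]phenyl}-8-(3-methylbut-2-en-1-yl)-7-[(triisopropylsilyl)oxy]-5-[2-(trimethylsilyl)ethoxy]-4H-chromen-4-one
Conditions: DMAP (0.3 equiv), DMF, 40 °C
Reagents that add atoms: none
Why: Amine-catalysed intramolecular oxa-Michael addition of the C8a phenol to the ynone β-carbon (6-endo-dig closure of O1–C2), the conjugate mode that gives the flavone and not the 5-exo aurone; the mild neutral conditions spare silyl ethers and prenyl groups.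

Step 16
Reactants: 32 the protected flavone of step 15
Product: 33 5,7-dihydroxy-2-[3-hydroxy-4-methoxy-5-(3-methylbut-2-en-1-yl)phenyl]-8-(3-methylbut-2-en-1-yl)-4H-chromen-4-one (CNP0221799.0)
Conditions: Bu4NF (6 equiv), DMF, 0 °C then 60 °C; AcOH quench
Reagents that add atoms: none
Why: Fluoride cleaves the two aryl silyl ethers at silicon and removes the 2-(trimethylsilyl)ethyl group by attack on silicon with β-elimination of ethylene, the O5 phenoxide being a good leaving group as a vinylogous carboxylate of the C4 carbonyl; no acid is used, so the prenyl groups do not cyclise onto the neighbouring phenols.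

**Compound list**

1 | 2-(trimethylsilyl)ethanol | C[Si](C)(C)CCO | starting material
2 | trichloroethylene | ClC=C(Cl)Cl | starting material
3 | {2-[(E)-1,2-dichloroethenoxy]ethyl}trimethylsilane | C[Si](C)(C)CCO/C(Cl)=C\Cl | intermediate
4 | lithium [2-(trimethylsilyl)ethoxy]acetylide | C[Si](C)(C)CCOC#[C-].[Li+] | intermediate (not isolated)
5 | [2-(ethynyloxy)ethyl]trimethylsilane | C[Si](C)(C)CCOC#C | intermediate
6 | acetone | CC(C)=O | starting material
7 | ketene | C=C=O | intermediate (not isolated)
8 | 3-[2-(trimethylsilyl)ethoxy]cyclobut-2-en-1-one | O=C1C=C(OCC[Si](C)(C)C)C1 | intermediate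
9 | prenyl bromide (1-bromo-3-methylbut-2-ene) | CC(C)=CCBr | starting material
10 | ethynylmagnesium bromide | C#C[Mg]Br | starting material
11 | 5-methylhex-4-en-1-yne | CC(C)=CCC#C | intermediate
12 | lithium 5-methylhex-4-en-1-yn-1-ide | CC(C)=CCC#[C-].[Li+] | intermediate (not isolated)
13 | lithium 5-methylhex-4-en-1-yn-1-olate | CC(C)=CCC#C[O-].[Li+] | intermediate (not isolated)
14 | triisopropyl[(5-methylhex-4-en-1-yn-1-yl)oxy]silane | CC(C)=CCC#CO[Si](C(C)C)(C(C)C)C(C)C | intermediate
15 | 3-[2-(trimethylsilyl)ethoxy]buta-1,3-dien-1-one (vinylketene) | C=C(OCC[Si](C)(C)C)C=C=O | intermediate (not isolated)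
16 | racemic 2-(3-methylbut-2-en-1-yl)-3-[(triisopropylsilyl)oxy]-4-{1-[2-(trimethylsilyl)ethoxy]ethenyl}cyclobut-2-en-1-one | O=C1C(CC=C(C)C)=C(O[Si](C(C)C)(C(C)C)C(C)C)C1C(=C)OCC[Si](C)(C)C | intermediate (not isolated)
17 | (3E)-2-(3-methylbut-2-en-1-yl)-3-[(triisopropylsilyl)oxy]-5-[2-(trimethylsilyl)ethoxy]hexa-1,3,5-trien-1-one (dienylketene, ketene and enol ether termini cis) | O=C=C(CC=C(C)C)/C(O[Si](C(C)C)(C(C)C)C(C)C)=C\C(=C)OCC[Si](C)(C)C | intermediate (not isolated)
18 | 2-(3-methylbut-2-en-1-yl)-3-[(triisopropylsilyl)oxy]-5-[2-(trimethylsilyl)ethoxy]cyclohexa-2,4-dien-1-one | O=C1CC(OCC[Si](C)(C)C)=CC(O[Si](C(C)C)(C(C)C)C(C)C)=C1CC=C(C)C | intermediate (not isolated)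
19 | 2-(3-methylbut-2-en-1-yl)-3-[(triisopropylsilyl)oxy]-5-[2-(trimethylsilyl)ethoxy]phenol | CC(C)=CCc1c(O)cc(OCC[Si](C)(C)C)cc1O[Si](C(C)C)(C(C)C)C(C)C | intermediate
20 | 2-hydroxy-3-(3-methylbut-2-en-1-yl)-4-[(triisopropylsilyl)oxy]-6-[2-(trimethylsilyl)ethoxy]benzaldehyde | CC(C)=CCc1c(O)c(C=O)c(OCC[Si](C)(C)C)cc1O[Si](C(C)C)(C(C)C)C(C)C | intermediate
21 | 5-bromovanillin | COc1cc(C=O)cc(Br)c1O | starting material
22 | 3-bromo-4,5-dihydroxybenzaldehyde | O=Cc1cc(O)c(O)c(Br)c1 | intermediate
23 | 3-bromo-5-hydroxy-4-methoxybenzaldehyde | COc1c(O)cc(C=O)cc1Br | intermediate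
24 | 3-bromo-4-methoxy-5-[(triisopropylsilyl)oxy]benzaldehyde | COc1c(O[Si](C(C)C)(C(C)C)C(C)C)cc(C=O)cc1Br | intermediate
25 | tributyl(3-methylbut-2-en-1-yl)stannane | CCCC[Sn](CCCC)(CCCC)CC=C(C)C | starting material
26 | 4-methoxy-3-(3-methylbut-2-en-1-yl)-5-[(triisopropylsilyl)oxy]benzaldehyde | COc1c(O[Si](C(C)C)(C(C)C)C(C)C)cc(C=O)cc1CC=C(C)C | intermediate
27 | [5-(2,2-dibromoethenyl)-2-methoxy-3-(3-methylbut-2-en-1-yl)phenoxy]triisopropylsilane | COc1c(O[Si](C(C)C)(C(C)C)C(C)C)cc(C=C(Br)Br)cc1CC=C(C)C | intermediate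
28 | lithium {4-methoxy-3-(3-methylbut-2-en-1-yl)-5-[(triisopropylsilyl)oxy]phenyl}acetylide | COc1c(O[Si](C(C)C)(C(C)C)C(C)C)cc(C#[C-])cc1CC=C(C)C.[Li+] | intermediate (not isolated)
29 | lithium phenoxide of aldehyde 20 | CC(C)=CCc1c([O-])c(C=O)c(OCC[Si](C)(C)C)cc1O[Si](C(C)C)(C(C)C)C(C)C.[Li+] | intermediate (not isolated)
30 | racemic 2-{1-hydroxy-3-[4-methoxy-3-(3-methylbut-2-en-1-yl)-5-(triisopropylsilyloxy)phenyl]prop-2-yn-1-yl}-6-(3-methylbut-2-en-1-yl)-5-(triisopropylsilyloxy)-3-[2-(trimethylsilyl)ethoxy]phenol | COc1c(O[Si](C(C)C)(C(C)C)C(C)C)cc(C#CC(O)c2c(O)c(CC=C(C)C)c(O[Si](C(C)C)(C(C)C)C(C)C)cc2OCC[Si](C)(C)C)cc1CC=C(C)C | intermediate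
31 | 1-{2-hydroxy-3-(3-methylbut-2-en-1-yl)-4-[(triisopropylsilyl)oxy]-6-[2-(trimethylsilyl)ethoxy]phenyl}-3-{4-methoxy-3-(3-methylbut-2-en-1-yl)-5-[(triisopropylsilyl)oxy]phenyl}prop-2-yn-1-one | COc1c(O[Si](C(C)C)(C(C)C)C(C)C)cc(C#CC(=O)c2c(O)c(CC=C(C)C)c(O[Si](C(C)C)(C(C)C)C(C)C)cc2OCC[Si](C)(C)C)cc1CC=C(C)C | intermediate
32 | 2-{4-methoxy-3-(3-methylbut-2-en-1-yl)-5-[(triisopropylsilyl)oxy]phenyl}-8-(3-methylbut-2-en-1-yl)-7-[(triisopropylsilyl)oxy]-5-[2-(trimethylsilyl)ethoxy]-4H-chromen-4-one | COc1c(O[Si](C(C)C)(C(C)C)C(C)C)cc(-c2cc(=O)c3c(OCC[Si](C)(C)C)cc(O[Si](C(C)C)(C(C)C)C(C)C)c(CC=C(C)C)c3o2)cc1CC=C(C)C | intermediate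
33 | 5,7-dihydroxy-2-[3-hydroxy-4-methoxy-5-(3-methylbut-2-en-1-yl)phenyl]-8-(3-methylbut-2-en-1-yl)-4H-chromen-4-one | COc1c(O)cc(-c2cc(=O)c3c(O)cc(O)c(CC=C(C)C)c3o2)cc1CC=C(C)C | target

**Count and risks**

Total steps: 16. Longest linear sequence: 9 steps (steps 1, 2, 3, 6, 7, 13, 14, 15, 16 from 1; equally steps 8 to 12 and 13 to 16 from 21).

Steps most likely to fail:

1. Step 6. The four-electron opening of the donor-stabilised (vinylogous ester) cyclobutenone may be slow at temperatures the partners tolerate, so that oligomerisation of the vinylketene or O-acylation of the product phenol by the vinylketene outruns the cycloaddition. Fallback: make the same vinylketene at room temperature from an acid chloride, so that no cyclobutenone opening is needed. It sets out from 1: conjugate addition of 1 to ethyl but-2-ynoate (catalytic NaH, THF) should give ethyl (2E)-3-[2-(trimethylsilyl)ethoxy]but-2-enoate F1. Saponification (LiOH, aqueous THF) gives (2E)-3-[2-(trimethylsilyl)ethoxy]but-2-enoic acid F2, and oxalyl chloride with catalytic DMF at 0 °C gives (2E)-3-[2-(trimethylsilyl)ethoxy]but-2-enoyl chloride F3. Slow addition of Et3N to F3 and 14 in toluene removes HCl across the γ-methyl group (the known route from unsaturated acid chlorides to vinylketenes) and forms 15 in the presence of its trap. Warming the resulting 16 to 80 °C completes the cascade, and the route is rejoined at 19.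

2. Step 13. The aldehyde is carried as an electron-rich phenoxide, so 1,2-addition of the acetylide may stall. The electron-rich benzylic, propargylic alcohol may also ionise toward an ortho-quinone methide during work-up. Fallback: mask the phenol before the addition. It sets out from 20: MOMCl and i-Pr2NEt give 2-(methoxymethoxy)-3-(3-methylbut-2-en-1-yl)-4-[(triisopropylsilyl)oxy]-6-[2-(trimethylsilyl)ethoxy]benzaldehyde F4. Addition of acetylide 28 to this neutral aldehyde gives the racemic MOM-protected propargylic alcohol F5, and MnO2 gives the MOM-protected ynone F6. The acetal, now chelated to the ketone, is removed with MgBr2·OEt2 in Et2O at 0 °C, and the route is rejoined at 31.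

3. Step 16. Once the C7 and C3' phenoxides have formed, the electron-rich polyanion may make β-elimination of the O5 silylethyl group slow, and forcing the temperature may degrade the flavone. Fallback: take off the O5 group first by chelation-assisted Lewis acid cleavage while O7 is still silylated, so that no free phenol flanks the C8 prenyl group. It sets out from 32: MgBr2·OEt2 in CH2Cl2, bound between the C4 carbonyl and O5, should give 5-hydroxy-2-{4-methoxy-3-(3-methylbut-2-en-1-yl)-5-[(triisopropylsilyl)oxy]phenyl}-8-(3-methylbut-2-en-1-yl)-7-[(triisopropylsilyl)oxy]-4H-chromen-4-one F7. Bu4NF in THF at 0 °C then removes the two silyl ethers, and the route is rejoined at 33.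

**Further compounds**

F1 | step 6 | ethyl (2E)-3-[2-(trimethylsilyl)ethoxy]but-2-enoate | CCOC(=O)/C=C(\C)OCC[Si](C)(C)C
F2 | step 6 | (2E)-3-[2-(trimethylsilyl)ethoxy]but-2-enoic acid | OC(=O)/C=C(\C)OCC[Si](C)(C)C
F3 | step 6 | (2E)-3-[2-(trimethylsilyl)ethoxy]but-2-enoyl chloride | ClC(=O)/C=C(\C)OCC[Si](C)(C)C
F4 | step 13 | 2-(methoxymethoxy)-3-(3-methylbut-2-en-1-yl)-4-[(triisopropylsilyl)oxy]-6-[2-(trimethylsilyl)ethoxy]benzaldehyde | COCOc1c(CC=C(C)C)c(O[Si](C(C)C)(C(C)C)C(C)C)cc(OCC[Si](C)(C)C)c1C=O
F5 | step 13 | racemic 1-{2-(methoxymethoxy)-3-(3-methylbut-2-en-1-yl)-4-[(triisopropylsilyl)oxy]-6-[2-(trimethylsilyl)ethoxy]phenyl}-3-{4-methoxy-3-(3-methylbut-2-en-1-yl)-5-[(triisopropylsilyl)oxy]phenyl}prop-2-yn-1-ol | COCOc1c(CC=C(C)C)c(O[Si](C(C)C)(C(C)C)C(C)C)cc(OCC[Si](C)(C)C)c1C(O)C#Cc1cc(O[Si](C(C)C)(C(C)C)C(C)C)c(OC)c(CC=C(C)C)c1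
F6 | step 13 | 1-{2-(methoxymethoxy)-3-(3-methylbut-2-en-1-yl)-4-[(triisopropylsilyl)oxy]-6-[2-(trimethylsilyl)ethoxy]phenyl}-3-{4-methoxy-3-(3-methylbut-2-en-1-yl)-5-[(triisopropylsilyl)oxy]phenyl}prop-2-yn-1-one | COCOc1c(CC=C(C)C)c(O[Si](C(C)C)(C(C)C)C(C)C)cc(OCC[Si](C)(C)C)c1C(=O)C#Cc1cc(O[Si](C(C)C)(C(C)C)C(C)C)c(OC)c(CC=C(C)C)c1
F7 | step 16 | 5-hydroxy-2-{4-methoxy-3-(3-methylbut-2-en-1-yl)-5-[(triisopropylsilyl)oxy]phenyl}-8-(3-methylbut-2-en-1-yl)-7-[(triisopropylsilyl)oxy]-4H-chromen-4-one | COc1c(O[Si](C(C)C)(C(C)C)C(C)C)cc(-c2cc(=O)c3c(O)cc(O[Si](C(C)C)(C(C)C)C(C)C)c(CC=C(C)C)c3o2)cc1CC=C(C)C
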